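(The rate constants were set for the occasion; what happens was integrated by code.)

Slowness in this flask sits in a pool, not in one species, so I hand it over as a pool: intermediate plus free target.

| flask | starting material | coupling partner | second reagent | time |
|---|---|---|---|---|
| summer | 0.0080 M | 0.0777 M | 0.0814 M | 25 min |
| autumn | 0.025 M | 0.0777 M | 0.0814 M | 25 min |
| spring | 0.080 M | 0.0777 M | 0.0814 M | 25 min |
| dusk | 0.20 M | 0.0777 M | 0.0814 M | 25 min |
| dawn | 0.60 M | 0.0777 M | 0.0814 M | 25 min |

    starting material + coupling partner → intermediate (k1 = 0.049 M⁻¹ s⁻¹)
    second reagent + intermediate ⇌ target (K2 = 9.1 M⁻¹, k2 = 0.15 M⁻¹ s⁻¹)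
    intermediate → side product (k3 = 0.0064 s⁻¹)
    crystals ⇌ target, rate k4*(cs4 - [target]) while solid is left; crystals form when [target] > cs4 (cs4 = 30 mM, k4 = 1.1 s⁻¹)

- [target] (only what is free in solution) at the end for summer, autumn, spring, dusk, dawn, in this order
- how that number moves from the first to the last of them (hardly changes / rises all the way / falls all the way / falls, then rises / rises, then falls)

- target is meant together with its crystals
- solid, in amounts per volume of the solution: crystals
- the concentration of target that is asked is that of its free form alone
- "hardly changes" means that all values lie within two and a half points (for a concentration: within two and a half percent of the largest)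
- run time (summer): 25 min

The coupling step feeds intermediate into the pool, and I follow one molecule there, holding second reagent at its charge (pseudo-first-order). As intermediate it meets a fork: it becomes target at a = 0.0122 s⁻¹, or side product at c = 0.0064 s⁻¹. As target it returns at b = 0.0165 s⁻¹. Side product is a one-way door and target a waiting room, so I call λ the drain rate of the pool: the smaller of two rates whose sum is a + b + c and whose product is c·b. That gives λ = 0.00332 s⁻¹, a half-life of 3.48 min. I leave the second reagent charge as it stands, since a and λ move with it. The sampling time matters too: 25 min is 7.18 of those half-lives, so once the feed is over a later sample reads lower.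

Dawn is the flask I can reckon. There coupling partner is the limiting reagent, its charge smaller than that of starting material, and with starting material held at its charge it is consumed at 0.0294 s⁻¹, faster than λ. I therefore treat it as one batch of intermediate born at the start. The two rates differ by 0.0285 s⁻¹, and once the faster one has faded, such a batch shows as target the fraction a over that difference, 0.429, of what the drain has left. So for dawn I commit to 2.29 × 10⁻⁴ M. Further I go only in shape: in spring the two charges stand close, so I expect the feed to tail off slowly and the peak to stand there.

The forecast gives 1.000 × 10⁻⁴ M, 3.600 × 10⁻⁴ M, 0.0014 M, 3.600 × 10⁻⁴ M and 2.000 × 10⁻⁴ M, so rises, then falls. It holds that “the whole pool bleeds to side product” at about 0.0035 per second, and its dawn value of 2.000 × 10⁻⁴ M stands below my 2.29 × 10⁻⁴ M.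

The flask gives 1.03 × 10⁻⁴ M, 3.88 × 10⁻⁴ M, 0.00139 M, 3.80 × 10⁻⁴ M and 2.25 × 10⁻⁴ M: rises, then falls. In dusk, coupling partner stands at 0.686% of its charge at 12.5 min, and target falls from 2.05% of the charged starting material then to 0.190% at 25.0 min, a reading of 10.8 against the 12.1 that λ gives for that interval.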